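**Assumption:** natural (2S)-liquiritigenin (the licorice aglycone) is bought as the (2S) enantiomer, with its er confirmed by chiral HPLC on receipt; it is the only chiral material used.

**Retrosynthetic overview**
1. 8 ⇒ 6 (glabrol): the 2H-pyran ring on ring B is closed last (O–CMe2 bond) by dehydrogenation and oxa-6π cyclisation under anodic DDQ catalysis.
2. 6 ⇒ 5: both C-prenyl C–C bonds (C8 and C3') come from a double aromatic Claisen shift of a bis(1,1-dimethylallyl) ether.
3. 5 ⇒ 4 + 3: Pd-catalysed O-tert-prenylation of (2S)-liquiritigenin 4, which supplies rings A, B, C and the only stereocentre; carbonate 3 is made from alcohol 1.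
4. Ring order: the chromanone (A/C) and ring B are bought intact; the only ring formed is the pyran of the chromene, in the last step.

**Route**

Step 1
Reactants: 1 2-methylbut-3-en-2-ol
Product: 3 tert-butyl (2-methylbut-3-en-2-yl) carbonate, via lithium 2-methylbut-3-en-2-olate 2 (not isolated)
Conditions: n-BuLi (1.05 equiv), THF, 0 °C; then Boc2O (1.1 equiv), 0 °C → rt
Reagents that add atoms: di-tert-butyl dicarbonate (Boc2O), CC(C)(C)OC(=O)OC(=O)OC(C)(C)C
Why: Alkoxycarbonylation of a pre-formed lithium tertiary alkoxide with Boc2O is a routine O-acylation (tert-butyl carbonate synthesis), and no stereocentre is involved.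

Step 2
Reactants: 4 (2S)-liquiritigenin [(2S)-7-hydroxy-2-(4-hydroxyphenyl)chroman-4-one]; 3 tert-butyl (2-methylbut-3-en-2-yl) carbonate (2.6 equiv)
Product: 5 (2S)-7-(2-methylbut-3-en-2-yloxy)-2-[4-(2-methylbut-3-en-2-yloxy)phenyl]chroman-4-one
Conditions: Pd(PPh3)4 (5 mol %), THF, 0 °C, 12 h; silica plug to remove Pd
Reagents that add atoms: none
Why: Decarboxylative Tsuji–Trost O-allylation, in which Pd(0) ionises 3 to a 1,1-dimethyl-π-allyl-Pd cation plus tert-butoxide that deprotonates the phenols in situ, each phenoxide attacks the more substituted allyl terminus at 0 °C to give the kinetic tertiary ether, and the cold, near-neutral medium leaves the base-sensitive C2 (S) centre untouched.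

Step 3
Reactants: 5 (2S)-7-(2-methylbut-3-en-2-yloxy)-2-[4-(2-methylbut-3-en-2-yloxy)phenyl]chroman-4-one
Product: 6 glabrol, (2S)-7-hydroxy-2-[4-hydroxy-3-(3-methylbut-2-enyl)phenyl]-8-(3-methylbut-2-enyl)chroman-4-one
Conditions: PhMe (0.05 M), 110 °C, 8 h, Ar, base-washed glassware
Reagents that add atoms: none
Why: Two independent aromatic Claisen [3,3] rearrangements of tertiary allyl aryl ethers (facile near 100 °C) transpose each allyl unit into a linear prenyl group; on ring A the shift goes to C8 because O1→C4=O conjugation fixes double-bond character in C7–C8 (the angular selectivity of 7-allyloxy-chromanones and -coumarins), on ring B both ortho carbons are equivalent, and the neutral non-polar medium does not open the pyranone ring, so C2 stays (S).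

Step 4
Reactants: 6 glabrol
Product: 8 (2S)-2-(2,2-dimethyl-2H-chromen-6-yl)-7-hydroxy-8-(3-methylbut-2-enyl)chroman-4-one (target CNP0156801.1), via ring-B o-quinone methide 7 (not isolated)
Conditions: DDQ (10 mol %), 2,6-lutidine (0.5 equiv), AcOH (5 equiv), nBu4NPF6 (0.1 M), CH2Cl2/MeCN (4:1), RVC(+)|Pt wire(−), undivided cell, anode at ca. +0.9 V vs Ag/AgCl (set by CV just positive of the DDQH2/DDQ wave), about 2.1 F/mol with HPLC control, 0 °C, dark
Reagents that add atoms: none
Why: Proposed new method: an anodically turned-over, catalytic-DDQ dehydrogenative cycloetherification that discriminates between two o-prenylphenols — DDQ removes a hydride (electron/H transfer inside a charge-transfer complex) from the benzylic–allylic CH2 of the ring-B prenyl group, whose 2,4-dialkylphenol ring is the better donor, loss of the phenolic proton gives the (Z)-vinyl o-quinone methide 7, and a thermal oxa-6π electrocyclisation closes the O–CMe2 bond of the 2,2-dimethyl-2H-chromene, while DDQH2 is re-oxidised at the anode below the onset of direct oxidation of either phenol and the protons leave as H2 at the cathode; ring A should be spared because its 7-OH is a vinylogous acid conjugated with the C4 ketone (estimated about 0.3 V harder to oxidise, and such rings typically need hot stoichiometric DDQ), the standing DDQ concentration is small and the charge is stopped near 2 F/mol, and C2 is not involved so it stays (S); the closest known reactions are the stoichiometric DDQ cyclisation of o-prenylphenols to 2,2-dimethylchromenes and anodically recycled DDQ in benzylic C–H oxidations and lactonisations, neither of which has been shown for this ring closure or for site selection between two prenylphenols.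

**Compound list**
1 | 2-methylbut-3-en-2-ol | C=CC(C)(C)O | starting material
2 | lithium 2-methylbut-3-en-2-olate | [Li+].[O-]C(C)(C)C=C | intermediate (not isolated)
3 | tert-butyl (2-methylbut-3-en-2-yl) carbonate | C=CC(C)(C)OC(=O)OC(C)(C)C | intermediate
4 | (2S)-liquiritigenin, (2S)-7-hydroxy-2-(4-hydroxyphenyl)chroman-4-one | Oc1ccc2c(c1)O[C@H](c1ccc(O)cc1)CC2=O | starting material
5 | (2S)-7-(2-methylbut-3-en-2-yloxy)-2-[4-(2-methylbut-3-en-2-yloxy)phenyl]chroman-4-one | C=CC(C)(C)Oc1ccc2c(c1)O[C@H](c1ccc(OC(C)(C)C=C)cc1)CC2=O | intermediate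
6 | glabrol, (2S)-7-hydroxy-2-[4-hydroxy-3-(3-methylbut-2-enyl)phenyl]-8-(3-methylbut-2-enyl)chroman-4-one | CC(C)=CCc1c(O)ccc2c1O[C@H](c1ccc(O)c(CC=C(C)C)c1)CC2=O | intermediate
7 | ring-B o-quinone methide, (2S)-7-hydroxy-8-(3-methylbut-2-enyl)-2-[(3Z)-3-(3-methylbut-2-enylidene)-4-oxocyclohexa-1,5-dien-1-yl]chroman-4-one | CC(C)=CCc1c(O)ccc2c1O[C@H](C1=C/C(=C/C=C(C)C)C(=O)C=C1)CC2=O | intermediate (not isolated)
8 | (2S)-2-(2,2-dimethyl-2H-chromen-6-yl)-7-hydroxy-8-(3-methylbut-2-enyl)chroman-4-one (shinflavanone, CNP0156801.1) | CC(C)=CCc1c(O)ccc2c1O[C@H](c1ccc3c(c1)C=CC(C)(C)O3)CC2=O | target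

**Step count**
Total steps: 4. Longest linear sequence: 4 (1 → 3 → 5 → 6 → 8); three operations from liquiritigenin 4.

**Three steps most likely to fail**

Step 4 (the proposed new step). The risks are competing closure on ring A or bis-chromene formation, and hydride loss from C2–H (para to the 4'-OH and α to oxygen), which would give a p-quinone methide and erode the er or lead to the flavone. The fallback uses known chemistry only, sets out from 4 and comes back at 8. Mono-O-alkylation of the more acidic 7-OH of 4 with carbonate 3 (1.05 equiv, Pd(PPh3)4, THF, 0 °C) gives (2S)-7-(2-methylbut-3-en-2-yloxy)-2-(4-hydroxyphenyl)chroman-4-one F1. Copper-catalysed propargylation of the remaining 4'-OH (3-chloro-3-methylbut-1-yne, CuCl2 cat., DBU, MeCN, 0 °C, er checked) gives (2S)-7-(2-methylbut-3-en-2-yloxy)-2-[4-(2-methylbut-3-yn-2-yloxy)phenyl]chroman-4-one F2. Heating F2 (o-xylene, 140 °C) runs the allyl Claisen shift on ring A and the aryl propargyl Claisen / 1,5-H shift / oxa-6π cascade on ring B, delivering 8 directly with no oxidation and therefore no ring-A/ring-B selectivity question.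

Step 3. The risks are the C6-prenyl regioisomer on ring A, thermal loss of isoprene from the tertiary ethers, and chroman formation. The fallback sets out from 4 and comes back at 6. Mitsunobu bis-O-prenylation under neutral conditions (3-methylbut-2-en-1-ol, PPh3, DIAD, THF, 0 °C → rt) gives (2S)-7-(3-methylbut-2-enyloxy)-2-[4-(3-methylbut-2-enyloxy)phenyl]chroman-4-one F3. An acidic-clay-promoted [1,3] O→C shift (montmorillonite K10 or Florisil, CH2Cl2, 0 °C → rt) then carries each prenyl group to the adjacent ortho carbon through a surface-bound ion pair and gives 6 without heating. This route does not guarantee C8 over C6 on ring A, so the two isomers would have to be separated by chromatography.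

Step 2. The risks are Pd-mediated re-ionisation of the tertiary ether on the electron-poor ring A, leading to the linear O-prenyl ether or C-allylation, and partial racemisation through the transient 4'-phenoxide. The fallback sets out from 4 and comes back at 5. Copper-catalysed bis-propargylation (3-chloro-3-methylbut-1-yne, CuCl2 cat., DBU, MeCN, 0 °C) gives (2S)-7-(2-methylbut-3-yn-2-yloxy)-2-[4-(2-methylbut-3-yn-2-yloxy)phenyl]chroman-4-one F4. Semi-hydrogenation of both terminal alkynes (H2 1 atm, Lindlar catalyst, quinoline, EtOAc, rt) then gives 5 with no palladium-allyl chemistry involved.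

**Further compounds**
F1 | step 4 | (2S)-7-(2-methylbut-3-en-2-yloxy)-2-(4-hydroxyphenyl)chroman-4-one | C=CC(C)(C)Oc1ccc2c(c1)O[C@H](c1ccc(O)cc1)CC2=O
F2 | step 4 | (2S)-7-(2-methylbut-3-en-2-yloxy)-2-[4-(2-methylbut-3-yn-2-yloxy)phenyl]chroman-4-one | C=CC(C)(C)Oc1ccc2c(c1)O[C@H](c1ccc(OC(C)(C)C#C)cc1)CC2=O
F3 | step 3 | (2S)-7-(3-methylbut-2-enyloxy)-2-[4-(3-methylbut-2-enyloxy)phenyl]chroman-4-one | CC(C)=CCOc1ccc2c(c1)O[C@H](c1ccc(OCC=C(C)C)cc1)CC2=O
F4 | step 2 | (2S)-7-(2-methylbut-3-yn-2-yloxy)-2-[4-(2-methylbut-3-yn-2-yloxy)phenyl]chroman-4-one | C#CC(C)(C)Oc1ccc2c(c1)O[C@H](c1ccc(OC(C)(C)C#C)cc1)CC2=O
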